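## The problem

The target is a germacranolide. Its ten-membered carbocycle (C1–C10) carries a trans 1,10-epoxide with a free hydroxymethyl group (C14) on C10, a Z C2=C3 alkene, and a cis 4,5-epoxide with the C15 methyl on C4. A butenolide is fused through O–C6 and C7; its tetrasubstituted C7=C11 alkene is exocyclic to the large ring and bears the C13 acetoxymethyl group. Six ring stereocentres (1R, 4R, 5S, 6S, 8S, 10S) and the (R) centre of the 2-methylbutanoate on O8 must be set. The C4/C5 epoxide is adjacent to C6 and can steer a nucleophile there. C8 is separated from C6 by the sp2 atom C7 and needs its own control, C10 is quaternary and remote, and C1 is adjacent to C10 and can be set from it. The molecule tolerates little: H6 is the γ-proton of the butenolide and sits next to an epoxide, so base can open the 4,5-epoxide by vinylogous β-elimination. The C13 acetate is an allylic leaving group on an electron-poor alkene, both epoxides become allylic once C2=C3 is present, and three ester carbonyls must survive while O14 stays free. Two features make a neutral ring closure possible. The Z C2=C3 alkene is a reduced alkyne whose C2 terminus can carry iodine and become a nucleophile, and the 14-hydroxy-1,10-epoxide is the Payne isomer of a 10,14-epoxy-1-ol, the product of adding C2 to a C1 aldehyde on an epoxidised C10.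

## Retrosynthesis

**27 to 26.** The O–C10 bond of the 1,10-epoxide is cut and O14 is reconnected to C10, giving the 10,14-epoxy-1-ol 26. This turns C1 into a carbinol, the retron for a carbonyl addition, and removes the need to epoxidise a medium-ring alkene face-selectively. The forward Payne rearrangement must invert C10 and keep C1, so 26 needs the (1R,10R) arrangement. The driving force is a trisubstituted epoxide and a primary alcohol.

**26 to 25.** The Z alkene is taken back to the C2≡C3 alkyne of cycloalkyne 25. No alkene geometry then has to be carried or created before ring closure. The forward step is a semi-hydrogenation that must stop at the alkene and spare both propargylic C–O bonds.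

**25 to 24 (ring opening).** The C1–C2 bond is cut, giving iodoalkyne aldehyde 24. Against cuts at C6–C7, C7–C8 or C9–C10, this one joins an sp carbon to a non-enolisable aldehyde and leaves butenolide, esters and both epoxides untouched. The two termini are inert towards each other until divalent chromium is added. The forward reaction must close a ten-membered ring and deliver C2 to the correct face of C1.

**24 to 21.** The aldehyde is taken back to alcohol 23, the iodoalkyne to silylalkyne 22, and the C10–C14 epoxide to the 2-substituted allylic alcohol 21. A Sharpless epoxidation sets the remote quaternary C10 under reagent control, which no neighbouring centre could do.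

**21 to 14 + 17 + 19.** Desilylation leads back to silyl ether 20. The O8 ester bond is cut to alcohol 18 and acid 19, and the C8–C9 bond is cut to butenolide aldehyde 14 and allylstannane 17. The allyl unit brings C9, C10, C14 and C1 in one piece at the alcohol oxidation level, so no ester reduction is needed next to the lactone. C8 has to be set by the catalyst because C6 cannot be trusted across C7. Stannane 17 comes from methallyl alcohol 15 through 16.

**14 to 9 + 10.** The C8 aldehyde is taken back to the vinyl group of 12, the acetate to alcohol 11, and the C11–C13 bond to iodide 9 and stannane 10. The C13 oxygen is therefore only present once C11 is sp2 and never sits β to an enolisable carbonyl.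

**9 to 7.** The lactone C12–O bond, the C7–vinyl bond and the C11–I bond are all cut, leading to hydroxy ynoate 7. One syn carbocupration with iodine capture fixes the tetrasubstituted alkene and places O6 cis to the ester.

**7 to 5 + 6.** The C6–C7 bond is cut to epoxy aldehyde 5 and ethyl propiolate 6. The forward acetylide addition must follow the Felkin–Anh sense set by the epoxide, which is the sense needed.

**5 to 1.** Aldehyde 5 comes from epoxy alcohol 4, and 4 from Z-enynol 3 by Sharpless epoxidation. Enynol 3 is the C-silylated form of commercial 1, which supplies C2–C6 and C15 with the Z geometry that becomes the cis epoxide.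

## Roads not taken

**Alternative 1:** The cut is C7–C8. In the forward sense C8 carries a tributylstannyl group and is tied through oxygen to C13, so the ring has thirteen members. n-BuLi exchanges tin for lithium, the carbanion attacks C7 in a [2,3]-Wittig–Still shift while O–C13 breaks, and the ring contracts to the ten-membered alcohol A1. Contraction of a larger ring avoids the entropic cost of direct medium-ring closure. The 1,10-epoxide and the Z alkene are already present, so neither a Payne step nor a semi-hydrogenation is needed; in that respect this road is better than the chosen one. Its weak points are an alkyllithium in the presence of two allylic epoxides and a sense of shift inside a thirteen-membered ring that decides C8 and is hard to predict. A1 is also far from the target: C12 must be oxidised and lactonised onto O6, the exocyclic C11=C13 alkene moved into the ring with oxygen transposed to C13, and three protecting groups exchanged, all on a bis-epoxide. The chosen plan has to answer for a strained cycloalkyne and a late base step, but its closure is neutral and its product is two steps from the target with every carbon at its final oxidation level.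

**Alternative 2:** The cuts are C6–C7 and O–C12. CrCl2 with catalytic NiCl2 converts a C7 iodide on a Z-β-iodo enoate into an alkenylchromium that adds to a C6 epoxy aldehyde, and the chromium alkoxide lactonises onto the cis methyl ester. Both rings close together and give A2, the C14 silyl ether of the target. After the key step only a desilylation remains, which is shorter and gentler than the chosen endgame. The nucleophile is a tetrasubstituted alkenyl iodide bearing an allylic acetate, so the alkenylchromium is hindered and zerovalent nickel can ionise the acetate. The open chain must already hold the Z alkene flanked by both epoxides plus an epoxy aldehyde through fragment assembly. C6 is set inside the macrocyclisation and a wrong epimer is locked into the lactone. The chosen plan sets C6 early in an open chain where epimers can be separated or corrected, uses an unhindered alkynyl iodide, and keeps the bis-allylic epoxide array out of the synthesis until the last two steps.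

**Alternative 3:** The cut is C9–C10. BF3·OEt2 promotes addition of the silyl enol ether of a C8 methyl ketone (carbon C9) to a C10 ketone next to a C1 chloride, giving the chlorohydrin A3; base then closes the 1,10-epoxide. One C–C bond formation builds the quaternary C10 and the ring, the epoxide oxygen is placed directly, and no strained alkyne is handled; these are real advantages. Against it, BF3·OEt2 meets a tertiary allylic 4,5-epoxide, and the α-chloro ketone centre at C1 is allylic and epimerisable. C8 arrives as a ketone that must be reduced selectively and acylated beside a β-hydroxy ketone prone to retro-aldol cleavage, and the epoxide closure still needs base. The chosen plan has the O8 ester in place before ring closure and uses a neutral reagent for it, at the price of the Payne relay.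

Key step: step 17

Assumption: germacranolide numbering (ring C1–C10, C11–C13 on the lactone side, C14 on C10, C15 on C4) is used for all intermediates, and (tributylstannyl)methanol 10 is taken as a purchasable reagent.

## Steps

Step 1
Reactants: 1 (Z)-3-methylpent-2-en-4-yn-1-ol
Product: 3 (Z)-3-methyl-5-(trimethylsilyl)pent-2-en-4-yn-1-ol, via bis-silyl ether 2 (not isolated)
Conditions: EtMgBr (2.2 equiv), THF, 0 °C to rt; Me3SiCl (2.3 equiv), 0 °C; then 1 M aq. HCl, 0 °C
Reagents that add atoms: chlorotrimethylsilane C[Si](C)(C)Cl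
Why: Double deprotonation and silylation of a propargylic-type alcohol, then selective hydrolysis of the O–Si bond; the C-silyl group masks the acidic alkyne proton for the cuprate and palladium steps.

Step 2
Reactants: 3 (Z)-3-methyl-5-(trimethylsilyl)pent-2-en-4-yn-1-ol
Product: 4 {(2S,3R)-3-methyl-3-[(trimethylsilyl)ethynyl]oxiran-2-yl}methanol
Conditions: Ti(OiPr)4 (0.2 equiv), L-(+)-diisopropyl tartrate (0.25 equiv), t-BuOOH (anhydrous, 2 equiv), 4 Å MS, CH2Cl2, −20 °C
Reagents that add atoms: tert-butyl hydroperoxide CC(C)(C)OO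
Why: Sharpless asymmetric epoxidation of a Z-3,3-disubstituted allylic alcohol with a small cis substituent; the L-(+)-tartrate complex delivers oxygen to the face that gives the (2S,3R) epoxide, which is C5 (S) and C4 (R) of the target, and the Z geometry becomes the cis relation of C3 and C6.

Step 3
Reactants: 4 {(2S,3R)-3-methyl-3-[(trimethylsilyl)ethynyl]oxiran-2-yl}methanol
Product: 5 (2R,3R)-3-methyl-3-[(trimethylsilyl)ethynyl]oxirane-2-carbaldehyde
Conditions: Dess–Martin periodinane (1.3 equiv), NaHCO3, CH2Cl2, 0 °C to rt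
Reagents that add atoms: none
Why: Dess–Martin oxidation under buffered, non-epimerising conditions; the descriptor at the aldehyde-bearing carbon changes only because of CIP priorities.

Step 4
Reactants: 5 (2R,3R)-3-methyl-3-[(trimethylsilyl)ethynyl]oxirane-2-carbaldehyde; 6 ethyl propiolate
Product: 7 ethyl (4S)-4-hydroxy-4-{(2S,3R)-3-methyl-3-[(trimethylsilyl)ethynyl]oxiran-2-yl}but-2-ynoate
Conditions: 6, LiN(SiMe3)2 (1.1 equiv), THF, −78 °C; then 5, −78 °C; AcOH quench at −78 °C
Reagents that add atoms: none
Why: Addition of a lithium acetylide to an α,β-epoxy aldehyde; in the Felkin–Anh arrangement the epoxide C–O bond lies anti to the incoming nucleophile, which passes H5, and this gives the anti (6S) carbinol required; the epimers are separable at this stage.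

Step 5
Reactants: 7 ethyl (4S)-4-hydroxy-4-{(2S,3R)-3-methyl-3-[(trimethylsilyl)ethynyl]oxiran-2-yl}but-2-ynoate
Product: 9 (5S)-3-iodo-5-{(2S,3R)-3-methyl-3-[(trimethylsilyl)ethynyl]oxiran-2-yl}-4-vinylfuran-2(5H)-one, via hydroxy iodo dienoate 8 (not isolated)
Conditions: LiN(SiMe3)2 (1.0 equiv), THF, −78 °C; (CH2=CH)2CuMgBr [from CH2=CHMgBr (3.0 equiv) and CuI (1.5 equiv)], −78 °C; I2, −78 °C; AcOH; then PPTS (cat.), CH2Cl2, rt
Reagents that add atoms: vinylmagnesium bromide C=C[Mg]Br; iodine II
Why: Syn carbocupration of a γ-alkoxy ynoate places the vinyl group on C7 and copper on C11, and iodinolysis with retention leaves O6 cis to the ester so that the hydroxy ester lactonises under mild acid; at −78 °C conjugate addition is expected to outpace SN2′ attack on the silyl-capped alkynyl epoxide.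

Step 6
Reactants: 9 (5S)-3-iodo-5-{(2S,3R)-3-methyl-3-[(trimethylsilyl)ethynyl]oxiran-2-yl}-4-vinylfuran-2(5H)-one; 10 (tributylstannyl)methanol
Product: 11 (5S)-3-(hydroxymethyl)-5-{(2S,3R)-3-methyl-3-[(trimethylsilyl)ethynyl]oxiran-2-yl}-4-vinylfuran-2(5H)-one
Conditions: 10 (1.5 equiv), Pd2(dba)3 (2.5 mol%), AsPh3 (20 mol%), CuI (10 mol%), NMP, 45 °C
Reagents that add atoms: none
Why: Stille hydroxymethylation of an α-iodo enoate, a fast coupling partner for zerovalent palladium; the neutral medium spares the epoxide and the acidic H6.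

Step 7
Reactants: 11 (5S)-3-(hydroxymethyl)-5-{(2S,3R)-3-methyl-3-[(trimethylsilyl)ethynyl]oxiran-2-yl}-4-vinylfuran-2(5H)-one
Product: 12 [(5S)-5-{(2S,3R)-3-methyl-3-[(trimethylsilyl)ethynyl]oxiran-2-yl}-2-oxo-4-vinyl-2,5-dihydrofuran-3-yl]methyl acetate
Conditions: Ac2O, pyridine, CH2Cl2, 0 °C
Reagents that add atoms: acetic anhydride CC(=O)OC(C)=O
Why: Acetylation of a primary allylic alcohol with a weak base; this installs the C13 acetate of the target, which also serves as protection through the following steps.

Step 8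
Reactants: 12 [(5S)-5-{(2S,3R)-3-methyl-3-[(trimethylsilyl)ethynyl]oxiran-2-yl}-2-oxo-4-vinyl-2,5-dihydrofuran-3-yl]methyl acetate
Product: 14 [(5S)-4-formyl-5-{(2S,3R)-3-methyl-3-[(trimethylsilyl)ethynyl]oxiran-2-yl}-2-oxo-2,5-dihydrofuran-3-yl]methyl acetate, via diol 13 (not isolated)
Conditions: OsO4 (2 mol%), NaIO4 (4 equiv), 2,6-lutidine (2 equiv), dioxane/H2O 3:1, rt
Reagents that add atoms: osmium tetroxide O=[Os](=O)(=O)=O; sodium periodate [Na+].[O-]I(=O)(=O)=O
Why: Lemieux–Johnson cleavage; OsO4 attacks only the terminal vinyl group, since the tetrasubstituted butenolide alkene is electron-poor and the silylalkyne is inert, and periodate cleaves the diol to the C8 aldehyde.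

Step 9
Reactants: 15 2-methylprop-2-en-1-ol
Product: 16 2-[(tributylstannyl)methyl]prop-2-en-1-ol
Conditions: n-BuLi (2.2 equiv), TMEDA (2.2 equiv), Et2O, 0 °C to rt; then Bu3SnCl (1.0 equiv), THF, −78 °C to rt
Reagents that add atoms: tributyltin chloride CCCC[Sn](Cl)(CCCC)CCCC
Why: Allylic metalation of methallyl alcohol to its O,C-dianion and stannylation at carbon, the softer and more nucleophilic site; the O–Sn bond, if formed, is lost on aqueous work-up.

Step 10
Reactants: 16 2-[(tributylstannyl)methyl]prop-2-en-1-ol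
Product: 17 tert-butyldimethyl({2-[(tributylstannyl)methyl]prop-2-en-1-yl}oxy)silane
Conditions: t-BuMe2SiCl, imidazole, DMF, rt
Reagents that add atoms: tert-butyldimethylsilyl chloride CC(C)(C)[Si](C)(C)Cl
Why: Standard silylation of a primary alcohol under basic conditions that do not protodestannylate the allylstannane.

Step 11
Reactants: 14 [(5S)-4-formyl-5-{(2S,3R)-3-methyl-3-[(trimethylsilyl)ethynyl]oxiran-2-yl}-2-oxo-2,5-dihydrofuran-3-yl]methyl acetate; 17 tert-butyldimethyl({2-[(tributylstannyl)methyl]prop-2-en-1-yl}oxy)silane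
Product: 18 [(5S)-4-[(1S)-4-{[tert-butyl(dimethyl)silyl]oxy}-1-hydroxy-3-methylidenebutyl]-5-{(2S,3R)-3-methyl-3-[(trimethylsilyl)ethynyl]oxiran-2-yl}-2-oxo-2,5-dihydrofuran-3-yl]methyl acetate
Conditions: 17 (1.5 equiv), (S)-BINOL (0.2 equiv), Ti(OiPr)4 (0.1 equiv), 4 Å MS, CH2Cl2, −20 °C
Reagents that add atoms: none
Why: Keck asymmetric allylation with a 2-substituted allylstannane; the (S)-BINOL/Ti(OiPr)4 catalyst directs the allyl group to the Si face of the electron-poor aldehyde and sets C8 as (S) under catalyst control, forming C8–C9 and bringing C9, C10, C14 and C1.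

Step 12
Reactants: 18 [(5S)-4-[(1S)-4-{[tert-butyl(dimethyl)silyl]oxy}-1-hydroxy-3-methylidenebutyl]-5-{(2S,3R)-3-methyl-3-[(trimethylsilyl)ethynyl]oxiran-2-yl}-2-oxo-2,5-dihydrofuran-3-yl]methyl acetate; 19 (R)-2-methylbutanoic acid
Product: 20 (1S)-1-[(2S)-4-(acetoxymethyl)-2-{(2S,3R)-3-methyl-3-[(trimethylsilyl)ethynyl]oxiran-2-yl}-5-oxo-2,5-dihydrofuran-3-yl]-4-{[tert-butyl(dimethyl)silyl]oxy}-3-methylidenebutyl (2R)-2-methylbutanoate
Conditions: 19 (1.5 equiv), DCC (1.6 equiv), DMAP (0.1 equiv), CH2Cl2, 0 °C to rt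
Reagents that add atoms: none
Why: Steglich esterification with retention at C8 and, at 0 °C with little DMAP, without epimerising the acid; it is run on freshly prepared 18 so that acetyl migration from O13 and translactonisation onto O8 have no time to occur.

Step 13
Reactants: 20 (1S)-1-[(2S)-4-(acetoxymethyl)-2-{(2S,3R)-3-methyl-3-[(trimethylsilyl)ethynyl]oxiran-2-yl}-5-oxo-2,5-dihydrofuran-3-yl]-4-{[tert-butyl(dimethyl)silyl]oxy}-3-methylidenebutyl (2R)-2-methylbutanoate
Product: 21 (1S)-1-[(2S)-4-(acetoxymethyl)-2-{(2S,3R)-3-methyl-3-[(trimethylsilyl)ethynyl]oxiran-2-yl}-5-oxo-2,5-dihydrofuran-3-yl]-4-hydroxy-3-methylidenebutyl (2R)-2-methylbutanoate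
Conditions: HF·pyridine, excess pyridine, THF, 0 °C to rt
Reagents that add atoms: none
Why: Buffered HF·pyridine cleaves the primary silyl ether and leaves the C-silyl alkyne, the esters and the epoxide intact; basic fluoride is avoided because of H6 and the alkynylsilane.

Step 14
Reactants: 21 (1S)-1-[(2S)-4-(acetoxymethyl)-2-{(2S,3R)-3-methyl-3-[(trimethylsilyl)ethynyl]oxiran-2-yl}-5-oxo-2,5-dihydrofuran-3-yl]-4-hydroxy-3-methylidenebutyl (2R)-2-methylbutanoate
Product: 22 (1S)-1-[(2S)-4-(acetoxymethyl)-2-{(2S,3R)-3-methyl-3-[(trimethylsilyl)ethynyl]oxiran-2-yl}-5-oxo-2,5-dihydrofuran-3-yl]-2-[(2S)-2-(hydroxymethyl)oxiran-2-yl]ethyl (2R)-2-methylbutanoate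
Conditions: Ti(OiPr)4 (0.2 equiv), L-(+)-diisopropyl tartrate (0.25 equiv), t-BuOOH (anhydrous), 4 Å MS, CH2Cl2, −20 °C
Reagents that add atoms: tert-butyl hydroperoxide CC(C)(C)OO
Why: Sharpless asymmetric epoxidation of a 2-substituted allylic alcohol; the L-(+)-tartrate complex sets the quaternary C10 under reagent control with the same facial sense as for 2-methylallyl alcohol, and only the allylic alcohol alkene reacts because the butenolide alkene is electron-poor and has no directing hydroxyl.

Step 15
Reactants: 22 (1S)-1-[(2S)-4-(acetoxymethyl)-2-{(2S,3R)-3-methyl-3-[(trimethylsilyl)ethynyl]oxiran-2-yl}-5-oxo-2,5-dihydrofuran-3-yl]-2-[(2S)-2-(hydroxymethyl)oxiran-2-yl]ethyl (2R)-2-methylbutanoate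
Product: 23 (1S)-1-[(2S)-4-(acetoxymethyl)-2-[(2S,3R)-3-(iodoethynyl)-3-methyloxiran-2-yl]-5-oxo-2,5-dihydrofuran-3-yl]-2-[(2S)-2-(hydroxymethyl)oxiran-2-yl]ethyl (2R)-2-methylbutanoate
Conditions: N-iodosuccinimide (1.2 equiv), AgNO3 (0.1 equiv), acetone, rt, dark
Reagents that add atoms: N-iodosuccinimide O=C1CCC(=O)N1I
Why: Silver-catalysed iododesilylation converts the alkynylsilane directly into the 1-iodoalkyne through an alkynylsilver species under neutral conditions.

Step 16
Reactants: 23 (1S)-1-[(2S)-4-(acetoxymethyl)-2-[(2S,3R)-3-(iodoethynyl)-3-methyloxiran-2-yl]-5-oxo-2,5-dihydrofuran-3-yl]-2-[(2S)-2-(hydroxymethyl)oxiran-2-yl]ethyl (2R)-2-methylbutanoate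
Product: 24 (1S)-1-[(2S)-4-(acetoxymethyl)-2-[(2S,3R)-3-(iodoethynyl)-3-methyloxiran-2-yl]-5-oxo-2,5-dihydrofuran-3-yl]-2-[(2R)-2-formyloxiran-2-yl]ethyl (2R)-2-methylbutanoate
Conditions: Dess–Martin periodinane (1.5 equiv), NaHCO3, CH2Cl2, 0 °C
Reagents that add atoms: none
Why: Dess–Martin oxidation to an aldehyde on quaternary C10 that cannot enolise or epimerise; the C10 descriptor changes from S to R only through CIP priorities, and the aldehyde is used directly.

Step 17
Reactants: 24 (1S)-1-[(2S)-4-(acetoxymethyl)-2-[(2S,3R)-3-(iodoethynyl)-3-methyloxiran-2-yl]-5-oxo-2,5-dihydrofuran-3-yl]-2-[(2R)-2-formyloxiran-2-yl]ethyl (2R)-2-methylbutanoate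
Product: 25 (1R,4R,5S,6S,8S,10R)-13-acetoxy-4,5:10,14-diepoxy-1-hydroxy-8-[(2R)-2-methylbutanoyloxy]germacr-7(11)-en-2-yn-12,6-olide
Conditions: CrCl2 (8 equiv), NiCl2 (1 mol%), THF, rt, slow addition of 24 to a final concentration of about 2 mM; aqueous sodium serinate work-up
Reagents that add atoms: none
Why: Two equivalents of divalent chromium reduce the C2–I bond, with zerovalent nickel from NiCl2 assisting by oxidative addition and transmetalation, to give an alkynyl trivalent chromium species that adds to the C1 aldehyde; the chromium alkoxide is released on work-up. The closest known reaction is the intramolecular Nozaki–Hiyama–Kishi alkynylation of iodoalkynyl aldehydes to ten-membered cycloalkynes. The ten-membered carbocycle closes by 10-exo-trig attack of C2 on the carbonyl carbon C1, forming C1–C2. The new stereocentre C1 is controlled by quaternary C10 in a Felkin–Anh arrangement: the C10–O bond lies anti to the incoming C2 and the nucleophile passes the small epoxide CH2 (C14) and not C9, which gives (1R) with O1 anti to the C10–O bond. The step needs chemoselectivity for the C(sp)–I bond, which the neutral reagent provides while butenolide, esters and epoxides are left alone. It also needs a non-enolisable aldehyde, which quaternary C10 guarantees. High dilution suppresses oligomers, and the nickel loading is kept low to avoid diyne homocoupling and ionisation of the C13 allylic acetate.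

Step 18
Reactants: 25 (1R,4R,5S,6S,8S,10R)-13-acetoxy-4,5:10,14-diepoxy-1-hydroxy-8-[(2R)-2-methylbutanoyloxy]germacr-7(11)-en-2-yn-12,6-olide
Product: 26 (1R,2Z,4R,5S,6S,8S,10R)-13-acetoxy-4,5:10,14-diepoxy-1-hydroxy-8-[(2R)-2-methylbutanoyloxy]germacra-2,7(11)-dien-12,6-olide
Conditions: H2 (1 atm), Pd/CaCO3 poisoned with Pb(OAc)2, quinoline, EtOAc, 0 °C
Reagents that add atoms: none
Why: Lindlar-type semi-hydrogenation adds hydrogen syn and gives the Z alkene; the strained cycloalkyne is the most reactive unsaturation, and the poisoned catalyst with quinoline should spare the tetrasubstituted butenolide alkene and the propargylic C–O bonds.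

Step 19
Reactants: 26 (1R,2Z,4R,5S,6S,8S,10R)-13-acetoxy-4,5:10,14-diepoxy-1-hydroxy-8-[(2R)-2-methylbutanoyloxy]germacra-2,7(11)-dien-12,6-olide
Product: 27 (1R,2Z,4R,5S,6S,8S,10S)-13-acetoxy-1,10:4,5-diepoxy-14-hydroxy-8-[(2R)-2-methylbutanoyloxy]germacra-2,7(11)-dien-12,6-olide
Conditions: KN(SiMe3)2 (1.0 equiv), THF, −78 to −30 °C; AcOH/pH 7 buffer quench at low temperature
Reagents that add atoms: none
Why: Payne rearrangement in an aprotic medium: the C1 alkoxide attacks C10 from the side opposite the C10–O14 bond (3-exo-tet), inverting C10 to (S), keeping C1 and freeing O14; it is driven by the trisubstituted epoxide and the primary alkoxide. One equivalent of a non-nucleophilic base at low temperature is chosen to avoid ester cleavage and deprotonation at C6.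

## Compound list

1 | (Z)-3-methylpent-2-en-4-yn-1-ol | C#C/C(C)=C\CO | starting material
2 | (Z)-trimethyl{[3-methyl-5-(trimethylsilyl)pent-2-en-4-yn-1-yl]oxy}silane | C[Si](C)(C)C#C/C(C)=C\CO[Si](C)(C)C | intermediate
3 | (Z)-3-methyl-5-(trimethylsilyl)pent-2-en-4-yn-1-ol | C[Si](C)(C)C#C/C(C)=C\CO | intermediate
4 | {(2S,3R)-3-methyl-3-[(trimethylsilyl)ethynyl]oxiran-2-yl}methanol | C[Si](C)(C)C#C[C@@]1(C)O[C@H]1CO | intermediate
5 | (2R,3R)-3-methyl-3-[(trimethylsilyl)ethynyl]oxirane-2-carbaldehyde | C[Si](C)(C)C#C[C@@]1(C)O[C@H]1C=O | intermediate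
6 | ethyl propiolate | C#CC(=O)OCC | starting material
7 | ethyl (4S)-4-hydroxy-4-{(2S,3R)-3-methyl-3-[(trimethylsilyl)ethynyl]oxiran-2-yl}but-2-ynoate | C[Si](C)(C)C#C[C@@]1(C)O[C@H]1[C@@H](O)C#CC(=O)OCC | intermediate
8 | ethyl (2E)-3-[(S)-hydroxy{(2S,3R)-3-methyl-3-[(trimethylsilyl)ethynyl]oxiran-2-yl}methyl]-2-iodopenta-2,4-dienoate | C[Si](C)(C)C#C[C@@]1(C)O[C@H]1[C@@H](O)/C(C=C)=C(/I)C(=O)OCC | intermediate
9 | (5S)-3-iodo-5-{(2S,3R)-3-methyl-3-[(trimethylsilyl)ethynyl]oxiran-2-yl}-4-vinylfuran-2(5H)-one | C[Si](C)(C)C#C[C@@]1(C)O[C@H]1[C@H]1OC(=O)C(I)=C1C=C | intermediate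
10 | (tributylstannyl)methanol | CCCC[Sn](CCCC)(CCCC)CO | starting material
11 | (5S)-3-(hydroxymethyl)-5-{(2S,3R)-3-methyl-3-[(trimethylsilyl)ethynyl]oxiran-2-yl}-4-vinylfuran-2(5H)-one | C[Si](C)(C)C#C[C@@]1(C)O[C@H]1[C@H]1OC(=O)C(CO)=C1C=C | intermediate
12 | [(5S)-5-{(2S,3R)-3-methyl-3-[(trimethylsilyl)ethynyl]oxiran-2-yl}-2-oxo-4-vinyl-2,5-dihydrofuran-3-yl]methyl acetate | C[Si](C)(C)C#C[C@@]1(C)O[C@H]1[C@H]1OC(=O)C(COC(C)=O)=C1C=C | intermediate
13 | [(5S)-4-(1,2-dihydroxyethyl)-5-{(2S,3R)-3-methyl-3-[(trimethylsilyl)ethynyl]oxiran-2-yl}-2-oxo-2,5-dihydrofuran-3-yl]methyl acetate (both carbinol epimers) | C[Si](C)(C)C#C[C@@]1(C)O[C@H]1[C@H]1OC(=O)C(COC(C)=O)=C1C(O)CO | intermediate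
14 | [(5S)-4-formyl-5-{(2S,3R)-3-methyl-3-[(trimethylsilyl)ethynyl]oxiran-2-yl}-2-oxo-2,5-dihydrofuran-3-yl]methyl acetate | C[Si](C)(C)C#C[C@@]1(C)O[C@H]1[C@H]1OC(=O)C(COC(C)=O)=C1C=O | intermediate
15 | 2-methylprop-2-en-1-ol | CC(=C)CO | starting material
16 | 2-[(tributylstannyl)methyl]prop-2-en-1-ol | CCCC[Sn](CCCC)(CCCC)CC(=C)CO | intermediate
17 | tert-butyldimethyl({2-[(tributylstannyl)methyl]prop-2-en-1-yl}oxy)silane | CCCC[Sn](CCCC)(CCCC)CC(=C)CO[Si](C)(C)C(C)(C)C | intermediate
18 | [(5S)-4-[(1S)-4-{[tert-butyl(dimethyl)silyl]oxy}-1-hydroxy-3-methylidenebutyl]-5-{(2S,3R)-3-methyl-3-[(trimethylsilyl)ethynyl]oxiran-2-yl}-2-oxo-2,5-dihydrofuran-3-yl]methyl acetate | C[Si](C)(C)C#C[C@@]1(C)O[C@H]1[C@H]1OC(=O)C(COC(C)=O)=C1[C@@H](O)CC(=C)CO[Si](C)(C)C(C)(C)C | intermediate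
19 | (R)-2-methylbutanoic acid | CC[C@@H](C)C(=O)O | starting material
20 | (1S)-1-[(2S)-4-(acetoxymethyl)-2-{(2S,3R)-3-methyl-3-[(trimethylsilyl)ethynyl]oxiran-2-yl}-5-oxo-2,5-dihydrofuran-3-yl]-4-{[tert-butyl(dimethyl)silyl]oxy}-3-methylidenebutyl (2R)-2-methylbutanoate | C[Si](C)(C)C#C[C@@]1(C)O[C@H]1[C@H]1OC(=O)C(COC(C)=O)=C1[C@H](CC(=C)CO[Si](C)(C)C(C)(C)C)OC(=O)[C@H](C)CC | intermediate
21 | (1S)-1-[(2S)-4-(acetoxymethyl)-2-{(2S,3R)-3-methyl-3-[(trimethylsilyl)ethynyl]oxiran-2-yl}-5-oxo-2,5-dihydrofuran-3-yl]-4-hydroxy-3-methylidenebutyl (2R)-2-methylbutanoate | C[Si](C)(C)C#C[C@@]1(C)O[C@H]1[C@H]1OC(=O)C(COC(C)=O)=C1[C@H](CC(=C)CO)OC(=O)[C@H](C)CC | intermediate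
22 | (1S)-1-[(2S)-4-(acetoxymethyl)-2-{(2S,3R)-3-methyl-3-[(trimethylsilyl)ethynyl]oxiran-2-yl}-5-oxo-2,5-dihydrofuran-3-yl]-2-[(2S)-2-(hydroxymethyl)oxiran-2-yl]ethyl (2R)-2-methylbutanoate | C[Si](C)(C)C#C[C@@]1(C)O[C@H]1[C@H]1OC(=O)C(COC(C)=O)=C1[C@H](C[C@]1(CO)CO1)OC(=O)[C@H](C)CC | intermediate
23 | (1S)-1-[(2S)-4-(acetoxymethyl)-2-[(2S,3R)-3-(iodoethynyl)-3-methyloxiran-2-yl]-5-oxo-2,5-dihydrofuran-3-yl]-2-[(2S)-2-(hydroxymethyl)oxiran-2-yl]ethyl (2R)-2-methylbutanoate | IC#C[C@@]1(C)O[C@H]1[C@H]1OC(=O)C(COC(C)=O)=C1[C@H](C[C@]1(CO)CO1)OC(=O)[C@H](C)CC | intermediate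
24 | (1S)-1-[(2S)-4-(acetoxymethyl)-2-[(2S,3R)-3-(iodoethynyl)-3-methyloxiran-2-yl]-5-oxo-2,5-dihydrofuran-3-yl]-2-[(2R)-2-formyloxiran-2-yl]ethyl (2R)-2-methylbutanoate | IC#C[C@@]1(C)O[C@H]1[C@H]1OC(=O)C(COC(C)=O)=C1[C@H](C[C@]1(C=O)CO1)OC(=O)[C@H](C)CC | intermediate
25 | (1R,4R,5S,6S,8S,10R)-13-acetoxy-4,5:10,14-diepoxy-1-hydroxy-8-[(2R)-2-methylbutanoyloxy]germacr-7(11)-en-2-yn-12,6-olide | CC[C@@H](C)C(=O)O[C@H]1C[C@@]2(CO2)[C@H](O)C#C[C@@]2(C)O[C@H]2[C@H]2OC(=O)C(COC(C)=O)=C12 | intermediate
26 | (1R,2Z,4R,5S,6S,8S,10R)-13-acetoxy-4,5:10,14-diepoxy-1-hydroxy-8-[(2R)-2-methylbutanoyloxy]germacra-2,7(11)-dien-12,6-olide | CC[C@@H](C)C(=O)O[C@H]1C[C@@]2(CO2)[C@H](O)/C=C\[C@@]2(C)O[C@H]2[C@H]2OC(=O)C(COC(C)=O)=C12 | intermediate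
27 | (1R,2Z,4R,5S,6S,8S,10S)-13-acetoxy-1,10:4,5-diepoxy-14-hydroxy-8-[(2R)-2-methylbutanoyloxy]germacra-2,7(11)-dien-12,6-olide (CNP0108300.1) | CC[C@@H](C)C(=O)O[C@H]1C[C@@]2(CO)O[C@@H]2/C=C\[C@@]2(C)O[C@H]2[C@H]2OC(=O)C(COC(C)=O)=C12 | target

## Step count and least certain steps

Total: 19 steps. Longest linear sequence: 17 steps (steps 1–8 and 11–19, from 1 to 27); steps 9 and 10 prepare stannane 17.

**Step 17 (key step).** The most likely failure is incomplete ring closure. The transition state has to bend the linear C1–C2≡C3–C4 unit into a ten-membered ring that already holds a cis epoxide and the sp2 atom C7, so protodemetalation of the alkynylchromium and intermolecular addition can compete. A second concern is loss of facial selectivity at C1 if the ring conformation overrides the Felkin–Anh preference. Fallback: the nucleophile is changed from an alkynyl to a Z-alkenyl chromium, which closes the less strained ring of the natural alkene and keeps the C1–C2 disconnection. From 23, diimide (from 2-nitrobenzenesulfonyl hydrazide and Et3N) reduces the iodoalkyne to the (Z)-iodoalkenyl epoxy alcohol F1. Dess–Martin oxidation gives the (Z)-iodoalkenyl epoxy aldehyde F2, and CrCl2 with catalytic NiCl2 closes the ring with retention of alkene geometry. The route is rejoined at 26 and step 18 is no longer needed.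

**Step 19.** The most likely failures are deprotonation at C6 followed by vinylogous β-elimination of the 4,5-epoxide, and acyl transfer from the C13 acetate or the O8 ester to the liberated primary alkoxide. Both arise because an allylic alkoxide in an aprotic medium is a strong base and nucleophile. Fallback: the order of the last two steps is exchanged. From 25 the rearrangement is run on the propargylic alcohol, which is about two pK units more acidic and gives a less basic alkoxide, with Cs2CO3 in MeCN at 0 °C. This gives the 1,10-epoxy cycloalkyne F3, and semi-hydrogenation over Pd/CaCO3 poisoned with Pb(OAc)2 then leads to 27.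

**Step 5.** The most likely failures are SN2′ opening of the alkynyl epoxide by excess cuprate and loss of alkene geometry in the alkenylcopper before iodine capture, which would leave an enoate that cannot lactonise. Fallback: the two groups are installed by palladium chemistry instead. From 7, Bu3SnSnBu3 and Pd(PPh3)4 add both tin groups syn across the ynoate with concomitant lactonisation to the bis(stannyl)butenolide F4. A Stille coupling with vinyl bromide at the more reactive β-stannane gives the vinyl stannyl butenolide F5, and iododestannylation with I2 returns to 9.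

**Step 4.** The most likely failure is poor facial selectivity at C6, because Felkin–Anh control by an epoxide is often modest with small lithium acetylides. Fallback: the stereocentre is set by reagent-controlled reduction instead. The mixture of 7 and its C6 epimer F6 is oxidised with Dess–Martin periodinane to the keto ynoate F7. A Midland reduction with (R)-Alpine-Borane, in which the alkynyl group acts as the small substituent, returns 7.

**Step 11.** The most likely failure is poor facial selectivity at C8, if a slow catalysed pathway lets the uncatalysed, substrate-biased addition compete or if the C6 centre opposes the catalyst. Fallback: both epimers are converged by changing the esterification. The (8R) epimer F8 is esterified with 19 under Mitsunobu conditions (PPh3, diisopropyl azodicarboxylate) with inversion at C8, rejoining the route at 20, while the (8S) alcohol 18 is acylated as in step 12.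

## Further compounds

F1 | step 17 | (1S)-1-[(2S)-4-(acetoxymethyl)-2-{(2S,3R)-3-[(Z)-2-iodoethenyl]-3-methyloxiran-2-yl}-5-oxo-2,5-dihydrofuran-3-yl]-2-[(2S)-2-(hydroxymethyl)oxiran-2-yl]ethyl (2R)-2-methylbutanoate | I/C=C\[C@@]1(C)O[C@H]1[C@H]1OC(=O)C(COC(C)=O)=C1[C@H](C[C@]1(CO)CO1)OC(=O)[C@H](C)CC
F2 | step 17 | (1S)-1-[(2S)-4-(acetoxymethyl)-2-{(2S,3R)-3-[(Z)-2-iodoethenyl]-3-methyloxiran-2-yl}-5-oxo-2,5-dihydrofuran-3-yl]-2-[(2R)-2-formyloxiran-2-yl]ethyl (2R)-2-methylbutanoate | I/C=C\[C@@]1(C)O[C@H]1[C@H]1OC(=O)C(COC(C)=O)=C1[C@H](C[C@]1(C=O)CO1)OC(=O)[C@H](C)CC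
F3 | step 19 | (1R,4R,5S,6S,8S,10S)-13-acetoxy-1,10:4,5-diepoxy-14-hydroxy-8-[(2R)-2-methylbutanoyloxy]germacr-7(11)-en-2-yn-12,6-olide | CC[C@@H](C)C(=O)O[C@H]1C[C@@]2(CO)O[C@@H]2C#C[C@@]2(C)O[C@H]2[C@H]2OC(=O)C(COC(C)=O)=C12
F4 | step 5 | (5R)-5-{(2S,3R)-3-methyl-3-[(trimethylsilyl)ethynyl]oxiran-2-yl}-3,4-bis(tributylstannyl)furan-2(5H)-one | C[Si](C)(C)C#C[C@@]1(C)O[C@H]1[C@H]1OC(=O)C([Sn](CCCC)(CCCC)CCCC)=C1[Sn](CCCC)(CCCC)CCCC
F5 | step 5 | (5S)-5-{(2S,3R)-3-methyl-3-[(trimethylsilyl)ethynyl]oxiran-2-yl}-3-(tributylstannyl)-4-vinylfuran-2(5H)-one | C[Si](C)(C)C#C[C@@]1(C)O[C@H]1[C@H]1OC(=O)C([Sn](CCCC)(CCCC)CCCC)=C1C=C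
F6 | step 4 | ethyl (4R)-4-hydroxy-4-{(2S,3R)-3-methyl-3-[(trimethylsilyl)ethynyl]oxiran-2-yl}but-2-ynoate | C[Si](C)(C)C#C[C@@]1(C)O[C@H]1[C@H](O)C#CC(=O)OCC
F7 | step 4 | ethyl 4-{(2R,3R)-3-methyl-3-[(trimethylsilyl)ethynyl]oxiran-2-yl}-4-oxobut-2-ynoate | C[Si](C)(C)C#C[C@@]1(C)O[C@H]1C(=O)C#CC(=O)OCC
F8 | step 11 | [(5S)-4-[(1R)-4-{[tert-butyl(dimethyl)silyl]oxy}-1-hydroxy-3-methylidenebutyl]-5-{(2S,3R)-3-methyl-3-[(trimethylsilyl)ethynyl]oxiran-2-yl}-2-oxo-2,5-dihydrofuran-3-yl]methyl acetate | C[Si](C)(C)C#C[C@@]1(C)O[C@H]1[C@H]1OC(=O)C(COC(C)=O)=C1[C@H](O)CC(=C)CO[Si](C)(C)C(C)(C)C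
A1 | alternative 1 | ten-membered 8-ol with 1,10- and 4,5-epoxides, Z-2-ene, 6-O-triethylsilyl, 14-O-tert-butyldimethylsilyl, C7–H and a 3-(4-methoxybenzyloxy)prop-1-en-2-yl group on C7 | O[C@H]1C[C@@]2(CO[Si](C)(C)C(C)(C)C)O[C@@H]2/C=C\[C@@]2(C)O[C@H]2[C@@H](O[Si](CC)(CC)CC)[C@H]1C(=C)COCc1ccc(OC)cc1
A2 | alternative 2 | 14-O-tert-butyldimethylsilyl ether of 27 | CC[C@@H](C)C(=O)O[C@H]1C[C@@]2(CO[Si](C)(C)C(C)(C)C)O[C@@H]2/C=C\[C@@]2(C)O[C@H]2[C@H]2OC(=O)C(COC(C)=O)=C12
A3 | alternative 3 | ten-membered 8-ketone with 10-hydroxy, 14-O-tert-butyldimethylsilyl, 1-chloro, Z-2-ene, 4,5-epoxide and the 13-acetoxy butenolide | O=C1C[C@](O)(CO[Si](C)(C)C(C)(C)C)[C@@H](Cl)/C=C\[C@@]2(C)O[C@H]2[C@H]2OC(=O)C(COC(C)=O)=C12
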